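The route rests on cutting ring C of the 7-methoxyflavanone unit at O1–C8a and C4–C4a. This frees ring A as 3,5-dimethoxybenzyne and leaves an open-chain (S)-β-silyloxy ester that already holds C2 and the finished second flavanone. In one fluoride-triggered operation the unmasked alkoxide adds to the aryne and the resulting aryl anion closes onto the ester, attaching ring A and closing ring C with C2 untouched. The step exploits the ortho pair O1 on C8a and acyl C4 on C4a beside the C5 oxygen, which polarises the aryne towards exactly this orientation. Chelation-controlled BCl3 cleavage finally frees 5-OH and keeps 7-OMe.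

Key step: step 9

Assumption: in the two catalyst-controlled steps (5 and 7) the catalyst antipode used is the one that gives the S centre. The sense quoted is inferred from benzaldehyde and from cyclic enones, and both antipodes are available.

Step 1
Reactants: 1 3,5-dimethoxyphenol
Product: 2 2-bromo-3,5-dimethoxyphenol
Conditions: NBS (1.0 equiv), CH2Cl2, −78 to 0 °C
Reagents that add atoms: N-bromosuccinimide, O=C1CCC(=O)N1Br
Why: Electrophilic aromatic bromination; the two equivalent positions between OH and OMe are less hindered than C4 between two methoxy groups, so one equivalent of NBS at low temperature should give mainly the 2-bromide.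

Step 2
Reactants: 2 2-bromo-3,5-dimethoxyphenol
Product: 5 3,5-dimethoxy-2-(trimethylsilyl)phenyl trifluoromethanesulfonate, via aryl trimethylsilyl ether 3 (not isolated), via lithium 2-silylphenoxide 4 (not isolated)
Conditions: HMDS, 80 °C, then evaporate; n-BuLi, THF, −100 to −78 °C; Tf2O, −78 to 23 °C
Reagents that add atoms: hexamethyldisilazane, C[Si](C)(C)N[Si](C)(C)C; trifluoromethanesulfonic anhydride, O=S(=O)(OS(=O)(=O)C(F)(F)F)C(F)(F)F
Why: O-silylation, bromine–lithium exchange and retro-Brook (O to C) silyl migration give the 2-silylphenoxide, which the anhydride traps; this is the standard one-pot passage from o-bromophenols to o-silylaryl triflates.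

Step 3
Reactants: 6 5,7-dihydroxy-4H-chromen-4-one
Product: 7 5,7-bis(benzyloxy)-4H-chromen-4-one
Conditions: BnBr (2.5 equiv), K2CO3 (3 equiv), DMF, 70 °C
Reagents that add atoms: benzyl bromide, BrCc1ccccc1
Why: Williamson ether synthesis; excess bromide in warm DMF should also alkylate the hydrogen-bonded 5-OH.

Step 4
Reactants: 8 4-(benzyloxy)-3-hydroxybenzaldehyde; 9 1-bromo-4-iodobenzene
Product: 10 4-(benzyloxy)-3-(4-bromophenoxy)benzaldehyde
Conditions: CuI (10 mol %), N,N-dimethylglycine hydrochloride (30 mol %), Cs2CO3 (2 equiv), dioxane, 90 °C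
Reagents that add atoms: none
Why: Ullmann ether synthesis with an amino acid ligand; copper activates C–I far faster than C–Br, so the bromide is kept as the later boron handle.

Step 5
Reactants: 10 4-(benzyloxy)-3-(4-bromophenoxy)benzaldehyde; 11 1-(tert-butyldimethylsilyloxy)-1-methoxyethene
Product: 13 methyl (3S)-3-[4-(benzyloxy)-3-(4-bromophenoxy)phenyl]-3-hydroxypropanoate, via trichlorosilyl ether 12 (not isolated)
Conditions: SiCl4 (1.5 equiv), binaphthyl-2,2'-diamine-derived bisphosphoramide with pentane-1,5-diyl tether (5 mol %, antipode for Si-face attack), CH2Cl2, −78 °C; then aqueous NaHCO3 work-up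
Reagents that add atoms: none
Why: Catalytic enantioselective Mukaiyama aldol addition with Lewis-base-activated SiCl4; the chiral phosphoramide-bound silyl cation binds the aldehyde and shields one face, so the acetate ketene acetal attacks the Si face through an open transition state and sets the S carbinol centre that becomes C2.

Step 6
Reactants: 13 methyl (3S)-3-[4-(benzyloxy)-3-(4-bromophenoxy)phenyl]-3-hydroxypropanoate
Product: 14 [4-(2-(benzyloxy)-5-[(1S)-1-hydroxy-3-methoxy-3-oxopropyl]phenoxy)phenyl]boronic acid
Conditions: B2(OH)4 (2 equiv), PdCl(2'-aminobiphenyl-2-yl)(XPhos) (second-generation XPhos palladacycle, 1 mol %), XPhos (2 mol %), KOAc (3 equiv), EtOH, 80 °C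
Reagents that add atoms: tetrahydroxydiboron, OB(O)B(O)O
Why: Miyaura-type borylation with tetrahydroxydiboron gives the free boronic acid directly, and the weak base should leave ester, carbinol centre and benzyl ether alone.

Step 7
Reactants: 14 the boronic acid; 7 5,7-bis(benzyloxy)-4H-chromen-4-one (1.5 equiv)
Product: 15 methyl (3S)-3-[4-(benzyloxy)-3-{4-[(2S)-5,7-bis(benzyloxy)-4-oxochroman-2-yl]phenoxy}phenyl]-3-hydroxypropanoate
Conditions: [Rh(OH)(cod)]2 (2.5 mol %), (S)-2,2'-bis[bis(3,4,5-trifluorophenyl)phosphino]-6,6'-dimethoxybiphenyl (5.5 mol %), CH2Cl2/H2O 10:1, 25 °C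
Reagents that add atoms: none
Why: Hayashi–Miyaura reaction on a chromone; the aryl–rhodium complex of the electron-poor (S)-biaryl bisphosphine inserts C2=C3 from one face only, which sets the second S centre under catalyst control far from the existing one, and base-free hydrolysis of the rhodium enolate keeps the new flavanone closed.

Step 8
Reactants: 15 the β-hydroxy ester
Product: 16 methyl (3S)-3-[4-(benzyloxy)-3-{4-[(2S)-5,7-bis(benzyloxy)-4-oxochroman-2-yl]phenoxy}phenyl]-3-[(trimethylsilyl)oxy]propanoate
Conditions: TMSCl (1.3 equiv), imidazole (2 equiv), CH2Cl2, 0 °C; filtration through Et3N-deactivated silica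
Reagents that add atoms: chlorotrimethylsilane, C[Si](C)(C)Cl
Why: Standard silylation of a secondary alcohol; it removes the only acidic proton so that the next step runs proton-free.

Step 9
Reactants: 16 the β-silyloxy ester; 5 3,5-dimethoxy-2-(trimethylsilyl)phenyl trifluoromethanesulfonate
Product: 19 (2S)-2-[4-(benzyloxy)-3-{4-[(2S)-5,7-bis(benzyloxy)-4-oxochroman-2-yl]phenoxy}phenyl]-5,7-dimethoxychroman-4-one, via 3,5-dimethoxybenzyne 17 (not isolated), via aryl anion adduct 18 (not isolated)
Conditions: 5 (2 equiv, added over 2 h), CsF (4 equiv), 18-crown-6 (4 equiv), THF, 0 to 23 °C; pH 7 buffer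
Reagents that add atoms: none
Why: Proposed new method: fluoride, and then the methoxide set free, strips silicon from both partners, so 5 collapses to aryne 17 while 16 releases its secondary alkoxide without any proton source; the alkoxide adds to the future C8a and the aryl anion 18, now at C4a, attacks the methyl ester and expels methoxide. The closest known reaction type is the aryne annulation of salicylate esters to xanthones (phenoxide addition, then acyl capture by the aryl anion), and the closure itself is that of a Parham cyclisation of a 3-aryloxypropanoate; what has not been shown is an aliphatic β-oxido ester as the partner. Ring C closes in the 6-exo-trig mode at the ester carbonyl. No stereocentre is made: the C2–O bond is never broken, so the S centre of 16 is carried over with retention and the S centre of the finished flavanone is a spectator. The step needs regioselectivity, and the methoxy group next to the triple bond secures it, because its inductive pull and the resulting distortion send nucleophiles to the far aryne carbon and place the charge beside the methoxy group, as is general for 3-alkoxyarynes. Retro-aldol cleavage, β-elimination and base-induced opening of either chromanone should be held back because free alkoxide or methoxide is re-silylated by 5, which thereby gives more aryne, so base never builds up.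

Step 10
Reactants: 19 the protected biflavanone
Product: 20 7-O-methyltetrahydroochnaflavone (2S,2''S)
Conditions: BCl3 (12 equiv), pentamethylbenzene (12 equiv), CH2Cl2, −78 to 0 °C; then MeOH and aqueous NH4Cl
Reagents that add atoms: none
Why: BCl3 with a cation scavenger cleaves aryl benzyl ethers at low temperature, and on warming the boron chelated between C4=O and the peri 5-OMe removes only that methyl group, so the unchelated 7-OMe and the diaryl ether should survive.

Compound list
1 | 3,5-dimethoxyphenol | COc1cc(O)cc(OC)c1 | starting material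
2 | 2-bromo-3,5-dimethoxyphenol | COc1cc(O)c(Br)c(OC)c1 | intermediate
3 | (2-bromo-3,5-dimethoxyphenoxy)trimethylsilane | COc1cc(O[Si](C)(C)C)c(Br)c(OC)c1 | intermediate
4 | lithium 3,5-dimethoxy-2-(trimethylsilyl)phenoxide | [Li+].COc1cc([O-])c([Si](C)(C)C)c(OC)c1 | intermediate
5 | 3,5-dimethoxy-2-(trimethylsilyl)phenyl trifluoromethanesulfonate | COc1cc(OS(=O)(=O)C(F)(F)F)c([Si](C)(C)C)c(OC)c1 | intermediate
6 | 5,7-dihydroxy-4H-chromen-4-one | O=c1ccoc2cc(O)cc(O)c12 | starting material
7 | 5,7-bis(benzyloxy)-4H-chromen-4-one | O=c1ccoc2cc(OCc3ccccc3)cc(OCc3ccccc3)c12 | intermediate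
8 | 4-(benzyloxy)-3-hydroxybenzaldehyde | O=Cc1ccc(OCc2ccccc2)c(O)c1 | starting material
9 | 1-bromo-4-iodobenzene | Brc1ccc(I)cc1 | starting material
10 | 4-(benzyloxy)-3-(4-bromophenoxy)benzaldehyde | O=Cc1ccc(OCc2ccccc2)c(Oc2ccc(Br)cc2)c1 | intermediate
11 | 1-(tert-butyldimethylsilyloxy)-1-methoxyethene | C=C(OC)O[Si](C)(C)C(C)(C)C | starting material
12 | methyl (3S)-3-[4-(benzyloxy)-3-(4-bromophenoxy)phenyl]-3-[(trichlorosilyl)oxy]propanoate | COC(=O)C[C@H](O[Si](Cl)(Cl)Cl)c1ccc(OCc2ccccc2)c(Oc2ccc(Br)cc2)c1 | intermediate
13 | methyl (3S)-3-[4-(benzyloxy)-3-(4-bromophenoxy)phenyl]-3-hydroxypropanoate | COC(=O)C[C@H](O)c1ccc(OCc2ccccc2)c(Oc2ccc(Br)cc2)c1 | intermediate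
14 | [4-(2-(benzyloxy)-5-[(1S)-1-hydroxy-3-methoxy-3-oxopropyl]phenoxy)phenyl]boronic acid | COC(=O)C[C@H](O)c1ccc(OCc2ccccc2)c(Oc2ccc(B(O)O)cc2)c1 | intermediate
15 | methyl (3S)-3-[4-(benzyloxy)-3-{4-[(2S)-5,7-bis(benzyloxy)-4-oxochroman-2-yl]phenoxy}phenyl]-3-hydroxypropanoate | COC(=O)C[C@H](O)c1ccc(OCc2ccccc2)c(Oc2ccc([C@@H]3CC(=O)c4c(OCc5ccccc5)cc(OCc5ccccc5)cc4O3)cc2)c1 | intermediate
16 | O-trimethylsilyl ether of 15 | COC(=O)C[C@H](O[Si](C)(C)C)c1ccc(OCc2ccccc2)c(Oc2ccc([C@@H]3CC(=O)c4c(OCc5ccccc5)cc(OCc5ccccc5)cc4O3)cc2)c1 | intermediate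
17 | 3,5-dimethoxybenzyne | COC1=CC(OC)=CC#C1 | intermediate
18 | caesium aryl anion formed by addition of the alkoxide of 16 to 17 (charge between the 5-methoxy carbon and the aryloxy carbon) | [Cs+].COC(=O)C[C@H](Oc1cc(OC)cc(OC)[c-]1)c1ccc(OCc2ccccc2)c(Oc2ccc([C@@H]3CC(=O)c4c(OCc5ccccc5)cc(OCc5ccccc5)cc4O3)cc2)c1 | intermediate
19 | (2S)-2-[4-(benzyloxy)-3-{4-[(2S)-5,7-bis(benzyloxy)-4-oxochroman-2-yl]phenoxy}phenyl]-5,7-dimethoxychroman-4-one | COc1cc(OC)c2c(c1)O[C@H](c1ccc(OCc3ccccc3)c(Oc3ccc([C@@H]4CC(=O)c5c(OCc6ccccc6)cc(OCc6ccccc6)cc5O4)cc3)c1)CC2=O | intermediate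
20 | 7-O-methyltetrahydroochnaflavone (2S,2''S) | COc1cc(O)c2c(c1)O[C@H](c1ccc(O)c(Oc3ccc([C@@H]4CC(=O)c5c(O)cc(O)cc5O4)cc3)c1)CC2=O | target

Total step count: 10. Longest linear sequence: 7 steps (steps 4 to 10, from 8 to 20).

Steps most likely to fail

Step 9. Several things may go wrong.
- Proton transfer from the ester α-position may quench the aryl anion before acyl capture.
- The free alkoxide may fragment by retro-aldol cleavage or β-elimination.
- Transient base may open a chromanone ring and erode configuration.

The fallback sets out from alcohol 15 and precursor 5 and makes the two bonds one after the other with known reactions. O–H insertion of 15 into the aryne from 5 (KF, 18-crown-6, THF, −20 °C) should give, with retention, methyl (3S)-3-aryl-3-(3,5-dimethoxyphenoxy)propanoate F1. Me3SnOH in 1,2-dichloroethane at 70 °C then cleaves the ester under near-neutral conditions to the corresponding 3-(3,5-dimethoxyphenoxy)propanoic acid F2. Finally (CF3CO)2O in CH2Cl2 at 0 °C closes ring C by intramolecular Friedel–Crafts acylation. The two ortho positions of the symmetric, very electron-rich aryl ether are equivalent, so one product is expected. The route is rejoined at 19.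

Step 7. Protodeboronation of the valuable boronic acid may outrun the slow insertion of the electron-rich chromone, or facial selectivity may be weak. The fallback sets out from 14 and 7 and moves stereocontrol from the C–C bond formation to a resolution.
- An achiral, more active catalyst (Pd(OCOCF3)2, 2,2'-bipyridine, aqueous MeOH, 60 °C) should give the mixture of epimers at the new chromanone C2, F3.
- Asymmetric transfer hydrogenation (RuCl(p-cymene)[(R,R)-TsDPEN], HCO2H/Et3N, EtOAc, 25 °C) is stopped near half conversion.
- It should reduce the 2R epimer faster, to the (2R,4R)-cis-flavan-4-ol F4.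
- F4 is removed by chromatography, and the untouched 2S ketone rejoins the route at 15.

Step 10. The Lewis acid may ionise the benzylic C2–O1 bond para to the oxygenated ring. That would cause epimerisation or opening to the chalcone, alongside C-benzylation of the phloroglucinol rings. The fallback sets out from 19 and separates the two tasks. Neutral hydrogenolysis (H2, Pd/C, EtOAc/THF, 23 °C) removes the three benzyl groups and should give the 5-O-methyl ether of the target, F5. The mild chelating reagent MgI2·OEt2 (THF, 50 °C) then removes only the methyl group peri to the carbonyl, which arrives at 20.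

Further compounds
F1 | step 9 | methyl (3S)-3-[4-(benzyloxy)-3-{4-[(2S)-5,7-bis(benzyloxy)-4-oxochroman-2-yl]phenoxy}phenyl]-3-(3,5-dimethoxyphenoxy)propanoate | COC(=O)C[C@H](Oc1cc(OC)cc(OC)c1)c1ccc(OCc2ccccc2)c(Oc2ccc([C@@H]3CC(=O)c4c(OCc5ccccc5)cc(OCc5ccccc5)cc4O3)cc2)c1
F2 | step 9 | (3S)-3-[4-(benzyloxy)-3-{4-[(2S)-5,7-bis(benzyloxy)-4-oxochroman-2-yl]phenoxy}phenyl]-3-(3,5-dimethoxyphenoxy)propanoic acid | OC(=O)C[C@H](Oc1cc(OC)cc(OC)c1)c1ccc(OCc2ccccc2)c(Oc2ccc([C@@H]3CC(=O)c4c(OCc5ccccc5)cc(OCc5ccccc5)cc4O3)cc2)c1
F3 | step 7 | mixture of 15 and its epimer at the chromanone C2 | COC(=O)C[C@H](O)c1ccc(OCc2ccccc2)c(Oc2ccc(C3CC(=O)c4c(OCc5ccccc5)cc(OCc5ccccc5)cc4O3)cc2)c1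
F4 | step 7 | methyl (3S)-3-[4-(benzyloxy)-3-{4-[(2R,4R)-5,7-bis(benzyloxy)-4-hydroxychroman-2-yl]phenoxy}phenyl]-3-hydroxypropanoate | COC(=O)C[C@H](O)c1ccc(OCc2ccccc2)c(Oc2ccc([C@H]3C[C@@H](O)c4c(OCc5ccccc5)cc(OCc5ccccc5)cc4O3)cc2)c1
F5 | step 10 | (2S)-2-[3-{4-[(2S)-5,7-dihydroxy-4-oxochroman-2-yl]phenoxy}-4-hydroxyphenyl]-5,7-dimethoxychroman-4-one | COc1cc(OC)c2c(c1)O[C@H](c1ccc(O)c(Oc3ccc([C@@H]4CC(=O)c5c(O)cc(O)cc5O4)cc3)c1)CC2=O
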